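## Structural features

The target is a 5,6,7,8-tetrahydro-1H-isochromen-8-one. A 2H-pyran ring (C1H2, O2, C3, C4) is fused through the tetrasubstituted C4a=C8a double bond to a cyclohexenone, so that O2–C3=C4–C4a=C8a–C8=O is one push–pull dienone; C3 carries an (E)-prop-1-enyl group. C7 (quaternary, methyl and acyloxy, R) and C6 (secondary hydroxyl, R) are adjacent stereocentres directly beside the C8 ketone, and their two oxygen substituents are cis on the carbocycle. The C7 oxygen is esterified by 4-hydroxy-2-methoxy-6-methylbenzoic acid: a 2,6-disubstituted benzoate on a tertiary alcohol, with the oxygen ortho to the carbonyl methylated and the para oxygen free. Fragile points are the tertiary ester next to a free cis hydroxyl (1,2-acyl shift), the C6 oxygen that is δ to the ketone through C5 and C4a=C8a (vinylogous β-elimination under base), the dienyl ether (acid) and the conjugated side chain. The real difficulties are (a) a doubly ortho-substituted aryl ester of a hindered tertiary α-ketol with the correct phenolic oxygen methylated, and (b) a C4a=C8a alkene bearing two different carbon arms that are joined through O2. The key step exploits the fact that C1' and C6' with the C6' methyl group are a but-2-ynoyl unit, and C2'–C5' with their oxygen pattern are a 1,1-dimethoxy-3-silyloxybuta-1,3-diene: the tertiary alcohol is acylated with a slim linear acid and the benzene ring is then grown on the ester.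

## Logic of the disconnections

Atom labels of the target (C1–C8a, primed for the arene) are used for all intermediates.

30 ⇒ 29 ⇒ 28 (handled as 27). The C6 O–Si bond is cut first, then O2–C3. O2 sits on the δ-carbon of the C8 dienone, so O2–C3 is the one ring bond an oxygen nucleophile can make by conjugate addition. Cutting it leaves a carbocycle with a one-carbon and a five-carbon arm on neighbouring sp2 carbons. The forward closure must occur at C3 (six-membered ring), not at C4 (five-membered ring). It is placed before the last desilylation so that base never meets a free C6 hydroxyl beside the C7 ester, and that desilylation must be buffered and non-basic.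

27 ⇒ 23. The C4a=C8a double bond is taken back to the saturated β-hydroxy ketone. The two arms then become the result of a conjugate addition and an enolate capture on a plain enone. The price is a dehydrogenation that must remove the hydrogen on C4a and leave the C1 hydrogens alone.

23 ⇒ 22 ⇒ 17 + 19. C1–C8a and C4–C4a are cut, giving an enone, a five-carbon enyne unit (19, from 18) and a one-carbon aldehyde. This is convergent, and the two new sp3 centres are erased later. The forward steps need 1,4- rather than 1,2-addition, a regiodefined enol ether (guaranteed, since C7 is quaternary) and an untouched E-alkene.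

17 ⇒ 16 ⇒ 15. The C4a=C8a unsaturation is removed and the aryl silyl ether is opened to the phenol. The enone is introduced only after the arene is complete, because it would be a second dienophile in the ring-forming step. Only C8a of 15 can enolise, so the dehydrogenation is regiospecific.

15 ⇒ 9 + 12. C1'–C2' and C5'–C6' are cut, so the arene falls apart into the ynoate 9 and the four-carbon diene 12. This reduces the hindered ester problem to acylation by a linear acid and encodes the 2-methoxy/4-hydroxy pattern in the diene, so no phenol differentiation is needed. The forward step demands one regiochemistry and a single dienophile. The precursor is therefore kept at the saturated ketone level with the C6 oxygen as a robust silyl ether.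

9 ⇒ 7 + 8. The ester C–O bond at C7 is cut. The forward acylation of a tertiary α-ketol must not isomerise the ynoate to an allene.

7 ⇒ 6 ⇒ 5 ⇒ 4 ⇒ 3. The C8 ketone is traced to a carbinol and the protecting groups are adjusted back to diol 4. Both C–O bonds at C7 and C6 are then cut together, because their cis relationship is the signature of a syn-dihydroxylation. The C8 alkoxy group of 3 serves twice: as the future ketone and as the element that directs the reagent to the opposite face. A carbene-catalysed ring closure of an open-chain keto aldehyde would be two steps shorter, but it would leave the relative configuration at C7 to reagent control. Here cis is the only possible outcome and only the facial selectivity is asked of the forward step.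

3 ⇒ 2 ⇒ 1. The O-benzyl bond and then the carbinol C–H bond are cut. The single stereocentre that controls all others comes from an enantioselective ketone reduction.

12 ⇒ 11 ⇒ 10 and 19 ⇒ 18. The diene is traced through its methyl ketone to a ketene acetal and an acetyl unit (O–Si and C–C cuts). The dibromodiene is traced to the enal by a C=C cut. Both are short side branches.

## Other disconnections considered

Alternative 1: Rauhut–Currier cyclisation and oxa-6π closure.
- Cut: C4a–C8a and O2–C1.
- Forward: in the acyclic enone–ynone A1 a nucleophilic phosphine or tertiary-amine catalyst adds to the vinyl ketone; the C8a enolate attacks the ynone β-carbon C4a (6-exo-dig); loss of the catalyst leaves the 1-oxatriene A2; oxa-6π electrocyclisation forms O2–C1 and gives A3, the bis-silyl ether of 30.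
- In favour: carbocycle and pyran arise in one operation. The pyran closes pericyclically, so the 5-exo/6-endo question of step 17 and both dehydrogenations (steps 12 and 16) disappear; on these points it is the better plan. The C6/C7 syn-diol could come from dihydroxylation of an acyclic trisubstituted alkene, the equal of step 3.
- Against: A1 carries two different Michael acceptors, and the catalyst must choose the vinyl ketone over the more electrophilic ynone. The C4a=C4 geometry must place the C3 carbonyl toward C1. The aryl ester on a tertiary alcohol must still be made, on a substrate less tolerant than 7.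
- Comparison: on structure it solves the pyran better and the ester worse. On mechanism the risk is concentrated in one cascade instead of being spread over known steps. On step economy the endgame is shorter but the synthesis of A1 is longer, so the totals should be similar.

Alternative 2: three-component conjugate alkynylation–hydroxymethylation.
- Cut: C4–C4a and C1–C8a.
- Forward: conjugate alkynylation of enone A4 under silyl triflate activation, then aqueous hydroxymethylation of the resulting enolate equivalent in the same flask, gives A5.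
- Relation to the chosen plan: A4 has the constitution of 17 and A5 that of 23, so this bond set is already steps 14 and 15. As a leading disconnection it differs only in the origin of the aryl ester, which would arrive as the preformed acid A6.
- In favour: the one-flask version saves an isolation (better on step count at this point). Regiochemistry is fixed by the quaternary C7 and the new stereocentres are irrelevant (equal).
- Against: esterifying the tertiary ketol with the 2,6-disubstituted acid A6 is the hardest acylation in the molecule. A6 needs its own synthesis with differentiation of two phenols. Adding water to excess silyl triflate generates triflic acid in the presence of the enol ether.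
- Comparison: structurally it leaves the central problem, the hindered ester, unsolved. Mechanistically it is identical for the C–C bonds. It is only shorter if the direct esterification works.

Alternative 3: ketene capture and biomimetic aromatisation.
- Cut: the ester C–O bond and C1'–C6'.
- Forward: thermolysis of the diketo-dioxinone A8 gives the acylketene A9, which is captured by the tertiary alcohol of the bicyclic core A7. The trioxooctanoate A10 closes by aldol condensation of chain C2 onto C7 and dehydrates to the resorcylate A11.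
- In favour: acylketenes acylate hindered tertiary alcohols without coupling agents, which is better than step 7 on this point. The arene is built last and convergently.
- Against: A11 is a 2,4-dihydroxybenzoate. The target needs the hydrogen-bonded ortho hydroxyl methylated and the more reactive para hydroxyl free, so a protect/methylate/deprotect sequence follows on a base-sensitive dienone. Thermolysis and aromatisation must be tolerated by the complete dienyl ether, and A7 must carry a free tertiary ketol through the enone chemistry.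
- Comparison: both plans grow the arene on the ester. The chosen plan is better on the O-methyl pattern, which the ketene acetal fixes. Alternative 3 is equal or better on the acylation itself and worse on step count once the phenol adjustments are added.

Key step: step 10

Abbreviations: TBS = tert-butyldimethylsilyl, TMS = trimethylsilyl, Tf = trifluoromethanesulfonyl, Bn = benzyl; "TBSO" = (tert-butyldimethylsilyl)oxy.

## Steps

Step 1
Reactants: 1 2-methylcyclohex-2-en-1-one
Product: 2 (1R)-2-methylcyclohex-2-en-1-ol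
Conditions: (S)-2-methyl-CBS-oxazaborolidine (10 mol %), BH3·SMe2, THF, −20 °C; MeOH quench
Reagents that add atoms: none
Why: Corey–Bakshi–Shibata reduction; the substituted alkenyl side of the enone acts as the large group, so the (S)-catalyst should deliver hydride to the face that gives the (R)-allylic alcohol, and low temperature favours 1,2-reduction over hydroboration.

Step 2
Reactants: 2 (1R)-2-methylcyclohex-2-en-1-ol
Product: 3 benzyl (1R)-2-methylcyclohex-2-en-1-yl ether
Conditions: NaH, BnBr, Bu4NI (cat.), THF, 0 °C → rt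
Reagents that add atoms: benzyl bromide, BrCc1ccccc1
Why: Williamson etherification at oxygen, so the stereocentre is untouched; benzyl is inert to osmylation and silylation and is later removed by hydrogenolysis without disturbing a silyl ether.

Step 3
Reactants: 3 benzyl (1R)-2-methylcyclohex-2-en-1-yl ether
Product: 4 (1R,2R,3R)-3-(benzyloxy)-2-methylcyclohexane-1,2-diol
Conditions: OsO4 (2 mol %), N-methylmorpholine N-oxide, acetone–H2O, rt
Reagents that add atoms: OsO4, O=[Os](=O)(=O)=O; N-methylmorpholine N-oxide, C[N+]1([O-])CCOCC1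
Why: Upjohn syn-dihydroxylation; both oxygens arrive on one face, and the reagent should approach anti to the allylic benzyloxy group (held pseudoaxial by the adjacent vinylic methyl), which sets C7 and C6 with their oxygens cis to each other and trans to the benzyloxy group.

Step 4
Reactants: 4 (1R,2R,3R)-3-(benzyloxy)-2-methylcyclohexane-1,2-diol
Product: 5 (1S,2R,6R)-2-(benzyloxy)-6-TBSO-1-methylcyclohexan-1-ol
Conditions: TBSOTf (1.1 equiv), 2,6-lutidine, CH2Cl2, −78 °C
Reagents that add atoms: tert-butyldimethylsilyl triflate, CC(C)(C)[Si](C)(C)OS(=O)(=O)C(F)(F)F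
Why: Silyl ether formation; at low temperature with one equivalent the secondary hydroxyl should react well before the tertiary one (the change of the C7 descriptor to S is a priority effect only).

Step 5
Reactants: 5 (1S,2R,6R)-2-(benzyloxy)-6-TBSO-1-methylcyclohexan-1-ol
Product: 6 (1R,2S,3R)-3-TBSO-2-methylcyclohexane-1,2-diol
Conditions: H2 (1 atm), Pd/C (10 %), EtOAc, rt
Reagents that add atoms: none
Why: Hydrogenolysis of the benzyl ether; the aprotic solvent keeps the silyl ether intact and no other reducible group is present.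

Step 6
Reactants: 6 (1R,2S,3R)-3-TBSO-2-methylcyclohexane-1,2-diol
Product: 7 (2R,3R)-3-TBSO-2-hydroxy-2-methylcyclohexan-1-one
Conditions: Dess–Martin periodinane, NaHCO3, CH2Cl2, 0 °C → rt
Reagents that add atoms: none
Why: Dess–Martin oxidation of the only secondary alcohol; the tertiary alcohol cannot be oxidised, C7 is quaternary and C6 is not α to the new ketone, so neither centre can epimerise or eliminate.

Step 7
Reactants: 7 (2R,3R)-3-TBSO-2-hydroxy-2-methylcyclohexan-1-one; 8 but-2-ynoic acid
Product: 9 (1R,2R)-2-TBSO-1-methyl-6-oxocyclohexyl but-2-ynoate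
Conditions: 8 (3 equiv), DCC, DMAP (0.2 equiv), CH2Cl2, −20 °C → rt
Reagents that add atoms: none
Why: Steglich esterification; the linear sp-hybridised acyl group meets little steric resistance at the tertiary α-ketol, and sub-stoichiometric DMAP at low temperature limits alkyne-to-allene isomerisation and conjugate addition of the catalyst.

Step 8
Reactants: 10 1,1-dimethoxyethene
Product: 11 4,4-dimethoxybut-3-en-2-one
Conditions: AcCl, Et3N, Et2O, 0 °C → rt
Reagents that add atoms: acetyl chloride, CC(=O)Cl
Why: C-acylation of the nucleophilic ketene acetal followed by loss of HCl to the amine gives the vinylogous ester.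

Step 9
Reactants: 11 4,4-dimethoxybut-3-en-2-one
Product: 12 1,1-dimethoxy-3-(trimethylsilyloxy)buta-1,3-diene
Conditions: LiN(i-Pr)2, THF, −78 °C; TMSCl
Reagents that add atoms: chlorotrimethylsilane, C[Si](C)(C)Cl
Why: Kinetic deprotonation of the methyl ketone and O-silylation of the enolate (silyl enol ether formation); the diene is used without chromatography.

Step 10
Reactants: 9 (1R,2R)-2-TBSO-1-methyl-6-oxocyclohexyl but-2-ynoate; 12 1,1-dimethoxy-3-(trimethylsilyloxy)buta-1,3-diene
Product: 15 (1R,2R)-2-TBSO-1-methyl-6-oxocyclohexyl 4-hydroxy-2-methoxy-6-methylbenzoate, via cyclohexa-1,4-diene cycloadduct 13 (not isolated), via aryl trimethylsilyl ether 14 (not isolated)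
Conditions: 12 (3 equiv), PhMe, 115 °C, sealed tube; then 0.1 M aq. HCl, THF, 0 °C
Reagents that add atoms: none
Why: Normal-electron-demand Diels–Alder reaction of the electron-rich diene with the ynoate followed by aromatisation; the closest known reaction type is the thermal cycloaddition–aromatisation of 1,1-dialkoxy-3-silyloxybuta-1,3-dienes with alk-2-ynoates to 4-hydroxy-2-alkoxy-6-alkylbenzoates. Bond formation is asynchronous: the CH2 terminus of the diene, which carries the largest HOMO coefficient because the silyloxy and both methoxy groups feed it, bonds to the ynoate β-carbon (future C6'), and the ketene-acetal carbon bonds to the α-carbon (future C1'), so C5'–C6' and C1'–C2' are the new bonds and both methoxy groups arrive on C2'. The six-membered carbocycle closes in one intermolecular suprafacial [4+2] event to give 13; loss of one methanol across C2'/C5' gives 14, and the dilute acid work-up removes the trimethylsilyl group to free the C4' phenol. No stereocentre is formed; C6 and C7 take part in no bond change and the medium is neutral and aprotic, so their configuration is carried through. The selectivity needed is regiochemical (which oxygen ends ortho to the ester) and chemical (ynoate only): the first is fixed by the matched polarisation of the partners, the second by the absence of any other dienophile, since the ketone is still saturated and neither it nor the silyl ether reacts with the diene without a Lewis acid. The diene is used in excess because the methanol set free consumes part of it.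

Step 11
Reactants: 15 (1R,2R)-2-TBSO-1-methyl-6-oxocyclohexyl 4-hydroxy-2-methoxy-6-methylbenzoate
Product: 16 (1R,6R)-2,6-bis(TBSO)-1-methylcyclohex-2-en-1-yl 4-TBSO-2-methoxy-6-methylbenzoate
Conditions: TBSOTf (2.5 equiv), Et3N, CH2Cl2, 0 °C → rt
Reagents that add atoms: tert-butyldimethylsilyl triflate, CC(C)(C)[Si](C)(C)OS(=O)(=O)C(F)(F)F
Why: One reagent silylates the phenol and converts the ketone to its silyl enol ether by soft enolisation; only C8a can enolise because C7 is quaternary, so one regioisomer is possible.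

Step 12
Reactants: 16 (1R,6R)-2,6-bis(TBSO)-1-methylcyclohex-2-en-1-yl 4-TBSO-2-methoxy-6-methylbenzoate
Product: 17 (1R,6R)-6-TBSO-1-methyl-2-oxocyclohex-3-en-1-yl 4-TBSO-2-methoxy-6-methylbenzoate
Conditions: Pd(OAc)2 (1.1 equiv), MeCN, rt
Reagents that add atoms: none
Why: Saegusa–Ito oxidation; the enol ether transfers to divalent palladium and β-hydride elimination can only take the C4a hydrogen, giving the C4a=C8a enone and zerovalent palladium.

Step 13
Reactants: 18 (E)-but-2-enal
Product: 19 (3E)-1,1-dibromopenta-1,3-diene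
Conditions: CBr4, PPh3, CH2Cl2, 0 °C
Reagents that add atoms: carbon tetrabromide, BrC(Br)(Br)Br
Why: Corey–Fuchs dibromo-olefination (Wittig-type) of the aldehyde; the existing E-alkene is not involved.

Step 14
Reactants: 17 (1R,6R)-6-TBSO-1-methyl-2-oxocyclohex-3-en-1-yl 4-TBSO-2-methoxy-6-methylbenzoate; 19 (3E)-1,1-dibromopenta-1,3-diene
Product: 22 (1R,6R)-2,6-bis(TBSO)-1-methyl-4-[(3E)-pent-3-en-1-yn-1-yl]cyclohex-2-en-1-yl 4-TBSO-2-methoxy-6-methylbenzoate (C4a epimers), via lithium (E)-pent-3-en-1-ynide 20 (not isolated), via bromo[(E)-pent-3-en-1-ynyl]zinc 21 (not isolated)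
Conditions: 19, n-BuLi (2 equiv), THF, −78 → 0 °C; ZnBr2; then 17, TBSOTf, Et2O–THF, −40 °C
Reagents that add atoms: tert-butyldimethylsilyl triflate, CC(C)(C)[Si](C)(C)OS(=O)(=O)C(F)(F)F
Why: The second Corey–Fuchs stage (bromine–lithium exchange, Fritsch–Buttenberg–Wiechell shift, deprotonation) gives the acetylide without isolating the volatile enyne, and transmetalation gives a zinc reagent that spares ester and ketone. Silyl-triflate-promoted conjugate alkynylation of the enone forms C4–C4a and traps the enolate as its silyl enol ether; the C4a configuration is irrelevant because it is erased in step 16.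

Step 15
Reactants: 22 (1R,6R)-2,6-bis(TBSO)-1-methyl-4-[(3E)-pent-3-en-1-yn-1-yl]cyclohex-2-en-1-yl 4-TBSO-2-methoxy-6-methylbenzoate
Product: 23 (1R,6R)-6-TBSO-3-(hydroxymethyl)-1-methyl-2-oxo-4-[(3E)-pent-3-en-1-yn-1-yl]cyclohexyl 4-TBSO-2-methoxy-6-methylbenzoate (C4a/C8a epimers)
Conditions: 37 % aq. HCHO, Yb(OTf)3 (20 mol %), THF, rt
Reagents that add atoms: formaldehyde, C=O
Why: Water-tolerant lanthanide-triflate-catalysed Mukaiyama aldol (hydroxymethylation) of the isolated silyl enol ether forms C1–C8a; isolating 22 first keeps triflic acid away from the enol ether, and the new centre is erased in step 16.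

Step 16
Reactants: 23 (1R,6R)-6-TBSO-3-(hydroxymethyl)-1-methyl-2-oxo-4-[(3E)-pent-3-en-1-yn-1-yl]cyclohexyl 4-TBSO-2-methoxy-6-methylbenzoate
Product: 27 (1R,6R)-6-TBSO-1-methyl-2-oxo-4-[(3E)-pent-3-en-1-yn-1-yl]-3-[(trimethylsilyloxy)methyl]cyclohex-3-en-1-yl 4-TBSO-2-methoxy-6-methylbenzoate, via bis(trimethylsilyl) enol ether 24 (not isolated), via α-phenylselanyl ketone 25 (not isolated), via selenoxide 26 (not isolated)
Conditions: TMSOTf (2.5 equiv), Et3N, CH2Cl2, 0 °C; PhSeCl (1.05 equiv), −78 °C; then 30 % H2O2, pyridine, CH2Cl2, 0 °C → rt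
Reagents that add atoms: trimethylsilyl triflate, C[Si](C)(C)OS(=O)(=O)C(F)(F)F
Why: Soft enolisation (only C8a is enolisable) and selenenylation of the enol ether, which should occur anti to the pseudoaxial alkynyl group on C4a and so place selenium syn to the C4a hydrogen. Selenoxide syn-elimination then runs into the ring, because selenoxides eliminate away from an oxygen-bearing carbon (C1) and toward the activated propargylic hydrogen, restoring C4a=C8a.

Step 17
Reactants: 27 (1R,6R)-6-TBSO-1-methyl-2-oxo-4-[(3E)-pent-3-en-1-yn-1-yl]-3-[(trimethylsilyloxy)methyl]cyclohex-3-en-1-yl 4-TBSO-2-methoxy-6-methylbenzoate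
Product: 29 (6R,7R)-6-TBSO-7-methyl-8-oxo-3-[(1E)-prop-1-en-1-yl]-5,6,7,8-tetrahydro-1H-isochromen-7-yl 4-hydroxy-2-methoxy-6-methylbenzoate, via hydroxymethyl enynone 28 (not isolated)
Conditions: K2CO3, MeOH, 0 °C
Reagents that add atoms: none
Why: Methanolysis removes the primary trimethylsilyl ether and the aryl silyl ether, and the C1 alkoxide then closes O2–C3 by 6-endo-dig oxa-Michael (1,6-) addition, either directly or after reversible δ-addition of methoxide and alkoxy exchange at C3. C3 is the δ-electrophilic carbon whereas C4 is not activated, which disfavours the 5-exo mode. The C6 oxygen is still silylated, so no acyl shift is possible under base.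

Step 18
Reactants: 29 (6R,7R)-6-TBSO-7-methyl-8-oxo-3-[(1E)-prop-1-en-1-yl]-5,6,7,8-tetrahydro-1H-isochromen-7-yl 4-hydroxy-2-methoxy-6-methylbenzoate
Product: 30 (6R,7R)-6-hydroxy-7-methyl-8-oxo-3-[(1E)-prop-1-en-1-yl]-5,6,7,8-tetrahydro-1H-isochromen-7-yl 4-hydroxy-2-methoxy-6-methylbenzoate
Conditions: HF·pyridine, pyridine, THF, 0 °C → rt
Reagents that add atoms: none
Why: Fluoride-mediated desilylation of the hindered secondary silyl ether in a buffered, weakly acidic medium, which should avoid both the 1,2-acyl shift to the freed C6 hydroxyl and base-induced elimination; no stereocentre is touched.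

## Compound list

1 | 2-methylcyclohex-2-en-1-one | CC1=CCCCC1=O | starting material
2 | (1R)-2-methylcyclohex-2-en-1-ol | O[C@@H]1CCCC=C1C | intermediate
3 | benzyl (1R)-2-methylcyclohex-2-en-1-yl ether | c1ccccc1CO[C@@H]1CCCC=C1C | intermediate
4 | (1R,2R,3R)-3-(benzyloxy)-2-methylcyclohexane-1,2-diol | C1C[C@@H](OCc2ccccc2)[C@](C)(O)[C@H](O)C1 | intermediate
5 | (1S,2R,6R)-2-(benzyloxy)-6-TBSO-1-methylcyclohexan-1-ol | C1C[C@@H](OCc2ccccc2)[C@](C)(O)[C@H](O[Si](C)(C)C(C)(C)C)C1 | intermediate
6 | (1R,2S,3R)-3-TBSO-2-methylcyclohexane-1,2-diol | C1C[C@@H](O)[C@](C)(O)[C@H](O[Si](C)(C)C(C)(C)C)C1 | intermediate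
7 | (2R,3R)-3-TBSO-2-hydroxy-2-methylcyclohexan-1-one | C1CC(=O)[C@](C)(O)[C@H](O[Si](C)(C)C(C)(C)C)C1 | intermediate
8 | but-2-ynoic acid | CC#CC(=O)O | starting material
9 | (1R,2R)-2-TBSO-1-methyl-6-oxocyclohexyl but-2-ynoate | C1CC(=O)[C@](C)(OC(=O)C#CC)[C@H](O[Si](C)(C)C(C)(C)C)C1 | intermediate
10 | 1,1-dimethoxyethene | C=C(OC)OC | starting material
11 | 4,4-dimethoxybut-3-en-2-one | CC(=O)C=C(OC)OC | intermediate
12 | 1,1-dimethoxy-3-(trimethylsilyloxy)buta-1,3-diene | COC(OC)=CC(=C)O[Si](C)(C)C | intermediate
13 | (1R,2R)-2-TBSO-1-methyl-6-oxocyclohexyl 6,6-dimethoxy-2-methyl-4-(trimethylsilyloxy)cyclohexa-1,4-diene-1-carboxylate | C1CC(=O)[C@](C)(OC(=O)C2=C(C)CC(O[Si](C)(C)C)=CC2(OC)OC)[C@H](O[Si](C)(C)C(C)(C)C)C1 | intermediate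
14 | (1R,2R)-2-TBSO-1-methyl-6-oxocyclohexyl 2-methoxy-6-methyl-4-(trimethylsilyloxy)benzoate | C1CC(=O)[C@](C)(OC(=O)c2c(C)cc(O[Si](C)(C)C)cc2OC)[C@H](O[Si](C)(C)C(C)(C)C)C1 | intermediate
15 | (1R,2R)-2-TBSO-1-methyl-6-oxocyclohexyl 4-hydroxy-2-methoxy-6-methylbenzoate | C1CC(=O)[C@](C)(OC(=O)c2c(C)cc(O)cc2OC)[C@H](O[Si](C)(C)C(C)(C)C)C1 | intermediate
16 | (1R,6R)-2,6-bis(TBSO)-1-methylcyclohex-2-en-1-yl 4-TBSO-2-methoxy-6-methylbenzoate | C1C=C(O[Si](C)(C)C(C)(C)C)[C@](C)(OC(=O)c2c(C)cc(O[Si](C)(C)C(C)(C)C)cc2OC)[C@H](O[Si](C)(C)C(C)(C)C)C1 | intermediate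
17 | (1R,6R)-6-TBSO-1-methyl-2-oxocyclohex-3-en-1-yl 4-TBSO-2-methoxy-6-methylbenzoate | C1=CC(=O)[C@](C)(OC(=O)c2c(C)cc(O[Si](C)(C)C(C)(C)C)cc2OC)[C@H](O[Si](C)(C)C(C)(C)C)C1 | intermediate
18 | (E)-but-2-enal | C/C=C/C=O | starting material
19 | (3E)-1,1-dibromopenta-1,3-diene | C/C=C/C=C(Br)Br | intermediate
20 | lithium (E)-pent-3-en-1-ynide | C/C=C/C#C[Li] | intermediate
21 | bromo[(E)-pent-3-en-1-ynyl]zinc | C/C=C/C#C[Zn]Br | intermediate
22 | (1R,6R)-2,6-bis(TBSO)-1-methyl-4-[(3E)-pent-3-en-1-yn-1-yl]cyclohex-2-en-1-yl 4-TBSO-2-methoxy-6-methylbenzoate (C4a epimers) | C/C=C/C#CC1C=C(O[Si](C)(C)C(C)(C)C)[C@](C)(OC(=O)c2c(C)cc(O[Si](C)(C)C(C)(C)C)cc2OC)[C@H](O[Si](C)(C)C(C)(C)C)C1 | intermediate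
23 | (1R,6R)-6-TBSO-3-(hydroxymethyl)-1-methyl-2-oxo-4-[(3E)-pent-3-en-1-yn-1-yl]cyclohexyl 4-TBSO-2-methoxy-6-methylbenzoate (C4a/C8a epimers) | C/C=C/C#CC1C(CO)C(=O)[C@](C)(OC(=O)c2c(C)cc(O[Si](C)(C)C(C)(C)C)cc2OC)[C@H](O[Si](C)(C)C(C)(C)C)C1 | intermediate
24 | (1R,6R)-6-TBSO-1-methyl-4-[(3E)-pent-3-en-1-yn-1-yl]-2-(trimethylsilyloxy)-3-[(trimethylsilyloxy)methyl]cyclohex-2-en-1-yl 4-TBSO-2-methoxy-6-methylbenzoate | C/C=C/C#CC1C(CO[Si](C)(C)C)=C(O[Si](C)(C)C)[C@](C)(OC(=O)c2c(C)cc(O[Si](C)(C)C(C)(C)C)cc2OC)[C@H](O[Si](C)(C)C(C)(C)C)C1 | intermediate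
25 | (1R,6R)-6-TBSO-1-methyl-2-oxo-4-[(3E)-pent-3-en-1-yn-1-yl]-3-(phenylselanyl)-3-[(trimethylsilyloxy)methyl]cyclohexyl 4-TBSO-2-methoxy-6-methylbenzoate | C/C=C/C#CC1C(CO[Si](C)(C)C)([Se]c3ccccc3)C(=O)[C@](C)(OC(=O)c2c(C)cc(O[Si](C)(C)C(C)(C)C)cc2OC)[C@H](O[Si](C)(C)C(C)(C)C)C1 | intermediate
26 | selenoxide of 25 (3-benzeneseleninyl) | C/C=C/C#CC1C(CO[Si](C)(C)C)([Se](=O)c3ccccc3)C(=O)[C@](C)(OC(=O)c2c(C)cc(O[Si](C)(C)C(C)(C)C)cc2OC)[C@H](O[Si](C)(C)C(C)(C)C)C1 | intermediate
27 | (1R,6R)-6-TBSO-1-methyl-2-oxo-4-[(3E)-pent-3-en-1-yn-1-yl]-3-[(trimethylsilyloxy)methyl]cyclohex-3-en-1-yl 4-TBSO-2-methoxy-6-methylbenzoate | C/C=C/C#CC1=C(CO[Si](C)(C)C)C(=O)[C@](C)(OC(=O)c2c(C)cc(O[Si](C)(C)C(C)(C)C)cc2OC)[C@H](O[Si](C)(C)C(C)(C)C)C1 | intermediate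
28 | (1R,6R)-6-TBSO-3-(hydroxymethyl)-1-methyl-2-oxo-4-[(3E)-pent-3-en-1-yn-1-yl]cyclohex-3-en-1-yl 4-hydroxy-2-methoxy-6-methylbenzoate | C/C=C/C#CC1=C(CO)C(=O)[C@](C)(OC(=O)c2c(C)cc(O)cc2OC)[C@H](O[Si](C)(C)C(C)(C)C)C1 | intermediate
29 | (6R,7R)-6-TBSO-7-methyl-8-oxo-3-[(1E)-prop-1-en-1-yl]-5,6,7,8-tetrahydro-1H-isochromen-7-yl 4-hydroxy-2-methoxy-6-methylbenzoate | C/C=C/C1=CC2=C(CO1)C(=O)[C@](C)(OC(=O)c1c(C)cc(O)cc1OC)[C@H](O[Si](C)(C)C(C)(C)C)C2 | intermediate
30 | (6R,7R)-6-hydroxy-7-methyl-8-oxo-3-[(1E)-prop-1-en-1-yl]-5,6,7,8-tetrahydro-1H-isochromen-7-yl 4-hydroxy-2-methoxy-6-methylbenzoate | C/C=C/C1=CC2=C(CO1)C(=O)[C@](C)(OC(=O)c1c(C)cc(O)cc1OC)[C@H](O)C2 | target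

## Step count and least certain steps

Total step count: 18. Longest linear sequence: 15 steps (steps 1–7, 10–12 and 14–18); steps 8–9 and step 13 are side branches.

Step 10 (key step). The most likely failure is a cycloaddition that is too slow for a β-methyl-substituted ynoate. Thermal decomposition of the diene, and its consumption by the methanol released on aromatisation, would then outrun ring formation, and aromatisation could stay incomplete. The fallback sets out from 7 and returns at 15. Ketol 7 would be esterified with but-3-ynoic acid (DCC, DMAP, then Et3N to complete the isomerisation of the 3-ynoate to the allene), giving (1R,2R)-2-TBSO-1-methyl-6-oxocyclohexyl buta-2,3-dienoate F1. Its terminal, unhindered C2=C3 bond is a more reactive dienophile of a different class. With 12, in the same orientation (diene CH2 terminus to the central allene carbon), it should give the 6-methylidene cyclohexene cycloadduct F2. On the same acidic work-up F2 loses methanol and moves the exocyclic double bond into the ring, which leads through 14 to 15.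

Step 15. The hindered TBS enol ether may be too weak a nucleophile, so that protodesilylation to the plain ketone, or retro-aldol loss of the one-carbon unit, competes with hydroxymethylation. The fallback sets out from 17 and returns at 25. Enone 17 would first be hydroxymethylated at C8a by a Morita–Baylis–Hillman reaction (aq. HCHO, imidazole cat., THF–H2O), giving (1R,6R)-6-TBSO-3-(hydroxymethyl)-1-methyl-2-oxocyclohex-3-en-1-yl 4-TBSO-2-methoxy-6-methylbenzoate F3. This is protected as its trimethylsilyl ether F4 (TMSCl, Et3N). Conjugate alkynylation with 21 and TBSOTf then gives the tetrasubstituted silyl enol ether F5, and PhSeCl converts it to selenide 25, from which step 16 continues.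

Step 16. Selenenylation may occur on the face syn to the alkynyl group, which leaves no syn hydrogen on C4a. The selenoxide may eliminate toward C1, or PhSeCl may add to the enyne. The fallback sets out from 23 and returns at 30. The primary alcohol of 23 would be oxidised (Dess–Martin periodinane) to the largely enolised 2-formyl ketone F6. DDQ dehydrogenation would give the 2-formyl enynone F7; here only C4a carries a hydrogen that can be lost, so the regiochemical question disappears. AgOTf-catalysed cycloisomerisation in methanol (carbonyl oxygen onto the activated alkyne, methanol capture at C1) would give the 1-methoxy-1H-isochromene F8. Ionic reduction (Et3SiH, BF3·OEt2, −78 °C) would give the bis-silyl ether of the target F9, and the conditions of step 18 remove both silyl groups to give 30.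

Step 17. The ring may close at C4 (5-exo) and then aromatise to a furan, intermolecular methanol addition may stall, or base may expel the C6 silyloxy group through the C5 dienolate. The fallback sets out from 27 and returns at 30. Et2NH in MeOH would add to C3 (1,6-addition) and release the primary alcohol, giving the δ-(diethylamino) dienone F10. With mild acid (pyridinium p-toluenesulfonate, CH2Cl2) the C1 hydroxyl displaces the amine at C3 by addition–elimination, which can only form the six-membered ring. This gives the bis-silyl ether of the target F9, the compound also reached in the fallback for step 16, and the conditions of step 18 then give 30.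

## Further compounds

F1 | step 10 | (1R,2R)-2-TBSO-1-methyl-6-oxocyclohexyl buta-2,3-dienoate | C1CC(=O)[C@](C)(OC(=O)C=C=C)[C@H](O[Si](C)(C)C(C)(C)C)C1
F2 | step 10 | (1R,2R)-2-TBSO-1-methyl-6-oxocyclohexyl 2,2-dimethoxy-6-methylidene-4-(trimethylsilyloxy)cyclohex-3-ene-1-carboxylate | C1CC(=O)[C@](C)(OC(=O)C2C(=C)CC(O[Si](C)(C)C)=CC2(OC)OC)[C@H](O[Si](C)(C)C(C)(C)C)C1
F3 | step 15 | (1R,6R)-6-TBSO-3-(hydroxymethyl)-1-methyl-2-oxocyclohex-3-en-1-yl 4-TBSO-2-methoxy-6-methylbenzoate | C1=C(CO)C(=O)[C@](C)(OC(=O)c2c(C)cc(O[Si](C)(C)C(C)(C)C)cc2OC)[C@H](O[Si](C)(C)C(C)(C)C)C1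
F4 | step 15 | (1R,6R)-6-TBSO-1-methyl-2-oxo-3-[(trimethylsilyloxy)methyl]cyclohex-3-en-1-yl 4-TBSO-2-methoxy-6-methylbenzoate | C1=C(CO[Si](C)(C)C)C(=O)[C@](C)(OC(=O)c2c(C)cc(O[Si](C)(C)C(C)(C)C)cc2OC)[C@H](O[Si](C)(C)C(C)(C)C)C1
F5 | step 15 | (1R,6R)-2,6-bis(TBSO)-1-methyl-4-[(3E)-pent-3-en-1-yn-1-yl]-3-[(trimethylsilyloxy)methyl]cyclohex-2-en-1-yl 4-TBSO-2-methoxy-6-methylbenzoate | C/C=C/C#CC1C(CO[Si](C)(C)C)=C(O[Si](C)(C)C(C)(C)C)[C@](C)(OC(=O)c2c(C)cc(O[Si](C)(C)C(C)(C)C)cc2OC)[C@H](O[Si](C)(C)C(C)(C)C)C1
F6 | step 16 | (1R,6R)-6-TBSO-3-formyl-1-methyl-2-oxo-4-[(3E)-pent-3-en-1-yn-1-yl]cyclohexyl 4-TBSO-2-methoxy-6-methylbenzoate | C/C=C/C#CC1C(C=O)C(=O)[C@](C)(OC(=O)c2c(C)cc(O[Si](C)(C)C(C)(C)C)cc2OC)[C@H](O[Si](C)(C)C(C)(C)C)C1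
F7 | step 16 | (1R,6R)-6-TBSO-3-formyl-1-methyl-2-oxo-4-[(3E)-pent-3-en-1-yn-1-yl]cyclohex-3-en-1-yl 4-TBSO-2-methoxy-6-methylbenzoate | C/C=C/C#CC1=C(C=O)C(=O)[C@](C)(OC(=O)c2c(C)cc(O[Si](C)(C)C(C)(C)C)cc2OC)[C@H](O[Si](C)(C)C(C)(C)C)C1
F8 | step 16 | (6R,7R)-6-TBSO-1-methoxy-7-methyl-8-oxo-3-[(1E)-prop-1-en-1-yl]-5,6,7,8-tetrahydro-1H-isochromen-7-yl 4-TBSO-2-methoxy-6-methylbenzoate | C/C=C/C1=CC2=C(C(OC)O1)C(=O)[C@](C)(OC(=O)c1c(C)cc(O[Si](C)(C)C(C)(C)C)cc1OC)[C@H](O[Si](C)(C)C(C)(C)C)C2
F9 | step 16 | (6R,7R)-6-TBSO-7-methyl-8-oxo-3-[(1E)-prop-1-en-1-yl]-5,6,7,8-tetrahydro-1H-isochromen-7-yl 4-TBSO-2-methoxy-6-methylbenzoate | C/C=C/C1=CC2=C(CO1)C(=O)[C@](C)(OC(=O)c1c(C)cc(O[Si](C)(C)C(C)(C)C)cc1OC)[C@H](O[Si](C)(C)C(C)(C)C)C2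
F10 | step 17 | (1R,6R)-6-TBSO-4-[(3E)-2-(diethylamino)penta-1,3-dien-1-yl]-3-(hydroxymethyl)-1-methyl-2-oxocyclohex-3-en-1-yl 4-TBSO-2-methoxy-6-methylbenzoate | C/C=C/C(N(CC)CC)=CC1=C(CO)C(=O)[C@](C)(OC(=O)c2c(C)cc(O[Si](C)(C)C(C)(C)C)cc2OC)[C@H](O[Si](C)(C)C(C)(C)C)C1
A1 | alternative 1 | (4R,5R,10E)-5-TBSO-4-methyl-3,9-dioxododeca-1,10-dien-7-yn-4-yl 4-TBSO-2-methoxy-6-methylbenzoate | C=CC(=O)[C@](C)(OC(=O)c1c(C)cc(O[Si](C)(C)C(C)(C)C)cc1OC)[C@H](O[Si](C)(C)C(C)(C)C)CC#CC(=O)/C=C/C
A2 | alternative 1 | (1R,6R)-6-TBSO-1-methyl-3-methylidene-2-oxo-4-[(3E)-2-oxopent-3-en-1-ylidene]cyclohexyl 4-TBSO-2-methoxy-6-methylbenzoate | C/C=C/C(=O)C=C1C(=C)C(=O)[C@](C)(OC(=O)c2c(C)cc(O[Si](C)(C)C(C)(C)C)cc2OC)[C@H](O[Si](C)(C)C(C)(C)C)C1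
A3 | alternative 1 | (6R,7R)-6-TBSO-7-methyl-8-oxo-3-[(1E)-prop-1-en-1-yl]-5,6,7,8-tetrahydro-1H-isochromen-7-yl 4-TBSO-2-methoxy-6-methylbenzoate | C/C=C/C1=CC2=C(CO1)C(=O)[C@](C)(OC(=O)c1c(C)cc(O[Si](C)(C)C(C)(C)C)cc1OC)[C@H](O[Si](C)(C)C(C)(C)C)C2
A4 | alternative 2 | (1R,6R)-6-TBSO-1-methyl-2-oxocyclohex-3-en-1-yl 4-TBSO-2-methoxy-6-methylbenzoate | C1=CC(=O)[C@](C)(OC(=O)c2c(C)cc(O[Si](C)(C)C(C)(C)C)cc2OC)[C@H](O[Si](C)(C)C(C)(C)C)C1
A5 | alternative 2 | (1R,6R)-6-TBSO-3-(hydroxymethyl)-1-methyl-2-oxo-4-[(3E)-pent-3-en-1-yn-1-yl]cyclohexyl 4-TBSO-2-methoxy-6-methylbenzoate | C/C=C/C#CC1C(CO)C(=O)[C@](C)(OC(=O)c2c(C)cc(O[Si](C)(C)C(C)(C)C)cc2OC)[C@H](O[Si](C)(C)C(C)(C)C)C1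
A6 | alternative 2 | 4-TBSO-2-methoxy-6-methylbenzoic acid | Cc1cc(O[Si](C)(C)C(C)(C)C)cc(OC)c1C(=O)O
A7 | alternative 3 | (6R,7R)-6-TBSO-7-hydroxy-7-methyl-3-[(1E)-prop-1-en-1-yl]-6,7-dihydro-1H-isochromen-8(5H)-one | C/C=C/C1=CC2=C(CO1)C(=O)[C@](C)(O)[C@H](O[Si](C)(C)C(C)(C)C)C2
A8 | alternative 3 | 6-(2,4-dioxopentyl)-2,2-dimethyl-4H-1,3-dioxin-4-one | CC(=O)CC(=O)CC1=CC(=O)OC(C)(C)O1
A9 | alternative 3 | 3,5,7-trioxooct-1-en-1-one | O=C=CC(=O)CC(=O)CC(C)=O
A10 | alternative 3 | (6R,7R)-6-TBSO-7-methyl-8-oxo-3-[(1E)-prop-1-en-1-yl]-5,6,7,8-tetrahydro-1H-isochromen-7-yl 3,5,7-trioxooctanoate | C/C=C/C1=CC2=C(CO1)C(=O)[C@](C)(OC(=O)CC(=O)CC(=O)CC(C)=O)[C@H](O[Si](C)(C)C(C)(C)C)C2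
A11 | alternative 3 | (6R,7R)-6-TBSO-7-methyl-8-oxo-3-[(1E)-prop-1-en-1-yl]-5,6,7,8-tetrahydro-1H-isochromen-7-yl 2,4-dihydroxy-6-methylbenzoate | C/C=C/C1=CC2=C(CO1)C(=O)[C@](C)(OC(=O)c1c(C)cc(O)cc1O)[C@H](O[Si](C)(C)C(C)(C)C)C2
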